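**Plan**
- Unit 2 (the 6-linked flavone) is cut first: O1''–C2'' (oxidative chalcone closure), C2''–C3'' (aldol) and C4a''–C4'' (aryl C-acetylation). This leaves unit 1 with a 4-benzyloxy-2,6-dimethoxyphenyl group on C8.
- Unit 1 is then cut at C4a–C5: ring A unravels to a chain C8–C7–C6–C5 on a 4-pyranone, with C5/C6 from Meldrum's acid, C7 from CO2 and C8 from a benzaldehyde carbon.
- The feature that allows this: in unit 1, C8 is bonded to C8a, the oxygen-bearing carbon of pyranone ring C. A chain rooted at that carbon of a finished pyranone can reach only C4a, so the 8-aryl pattern is built in.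
- Forward order: ring C of unit 1 (triketone cyclodehydration), then ring A of unit 1 (ketene electrocyclization), then ring C of unit 2 on the trioxygenated benzene, which becomes ring A of unit 2.
- There are no stereocentres; the chalcone alkene and the sp3 centre at C8 are transient.

Key step: step 8

Remark: the target is drawn without an axial descriptor, so the hindered C8–C6'' biaryl axis is left uncontrolled (racemic atropisomers).

**Step 1**
Reactants: 1 4-hydroxy-2,6-dimethoxybenzaldehyde
Product: 2 4-(benzyloxy)-2,6-dimethoxybenzaldehyde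
Conditions: BnBr, K2CO3, DMF, rt
Reagents that add atoms: benzyl bromide, BrCc1ccccc1
Why: Williamson etherification of the only phenol; the benzyl group marks the oxygen that later becomes O1'' of unit 2.

**Step 2**
Reactants: 2 4-(benzyloxy)-2,6-dimethoxybenzaldehyde
Product: 3 5-(benzyloxy)-1,3-dimethoxy-2-[2-(methylsulfanyl)-2-(methylsulfinyl)ethenyl]benzene (alkene isomer mixture; racemic at sulfur)
Conditions: MeS(O)CH2SMe, benzyltrimethylammonium hydroxide (40% in MeOH, cat.), THF, reflux
Reagents that add atoms: methyl (methylsulfanyl)methyl sulfoxide, CS(=O)CSC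
Why: Knoevenagel-type condensation of the aldehyde with the anion of the formaldehyde dithioacetal S-oxide, the first half of the standard aldehyde-to-arylacetate homologation, which accepts electron-rich benzaldehydes.

**Step 3**
Reactants: 3 5-(benzyloxy)-1,3-dimethoxy-2-[2-(methylsulfanyl)-2-(methylsulfinyl)ethenyl]benzene
Product: 4 methyl [4-(benzyloxy)-2,6-dimethoxyphenyl]acetate
Conditions: HCl (g), MeOH, 0 °C to rt
Reagents that add atoms: methanol, CO
Why: acid-promoted methanolysis of the ketene dithioacetal S-oxide (Pummerer-type transfer of the oxidation level from sulfur to carbon) should give the arylacetic ester and dimethyl disulfide without touching the aryl benzyl ether.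

**Step 4**
Reactants: 4 methyl [4-(benzyloxy)-2,6-dimethoxyphenyl]acetate; 5 1-(4-methoxyphenyl)butane-1,3-dione
Product: 6 1-[4-(benzyloxy)-2,6-dimethoxyphenyl]-6-(4-methoxyphenyl)hexane-2,4,6-trione
Conditions: 5 (2.2 equiv), LiN(iPr)2 (4.4 equiv), THF, −78 to 0 °C; then 4, −78 °C to rt; 1 M HCl
Reagents that add atoms: none
Why: Claisen-type acylation of a β-diketone dianion at its terminal methyl carbanion by an ester is the classical 1,3,5-triketone synthesis; the excess dianion covers the acidity of the triketone formed and any enolization of the arylacetate.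

**Step 5**
Reactants: 6 1-[4-(benzyloxy)-2,6-dimethoxyphenyl]-6-(4-methoxyphenyl)hexane-2,4,6-trione
Product: 7 2-{[4-(benzyloxy)-2,6-dimethoxyphenyl]methyl}-6-(4-methoxyphenyl)-4H-pyran-4-one
Conditions: TFA, CH2Cl2, 0 °C to rt
Reagents that add atoms: none
Why: acid-catalysed cyclodehydration of a 1,3,5-triketone gives the 4-pyranone (either terminal carbonyl oxygen leads to the same ring), and acid favours this O-cyclization over the aldol path to a resorcinol.

**Step 6**
Reactants: 7 2-{[4-(benzyloxy)-2,6-dimethoxyphenyl]methyl}-6-(4-methoxyphenyl)-4H-pyran-4-one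
Product: 8 [4-(benzyloxy)-2,6-dimethoxyphenyl][6-(4-methoxyphenyl)-4-oxo-4H-pyran-2-yl]acetic acid (racemic)
Conditions: LiN(SiMe3)2 (1.2 equiv), THF, −78 °C; CO2 (g), −78 °C; cold 1 M HCl, extraction at 0 °C, used at once
Reagents that add atoms: carbon dioxide, O=C=O
Why: the CH2 group is benzylic and vinylogously α to the pyranone carbonyl, so γ-deprotonation of the 2-alkyl-4-pyranone gives an extended enolate that CO2 should carboxylate at the exocyclic carbon (carboxylation of a stabilized carbanion), the cold acidic quench returning the acid before it can lose CO2.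

**Step 7**
Reactants: 8 [4-(benzyloxy)-2,6-dimethoxyphenyl][6-(4-methoxyphenyl)-4-oxo-4H-pyran-2-yl]acetic acid; 9 Meldrum's acid (2,2-dimethyl-1,3-dioxane-4,6-dione)
Product: 11 5-{[4-(benzyloxy)-2,6-dimethoxyphenyl][6-(4-methoxyphenyl)-4-oxo-4H-pyran-2-yl]acetyl}-2,2-dimethyl-1,3-dioxane-4,6-dione (racemic; present mainly as its enol), via acid chloride 10 (not isolated)
Conditions: 1-chloro-N,N,2-trimethylprop-1-en-1-amine, CH2Cl2, 0 °C; then 9, pyridine, −20 to 0 °C
Reagents that add atoms: none
Why: neutral acid chloride formation with the α-chloroenamine followed by pyridine-mediated C-acylation of Meldrum's acid is the standard entry to acyl Meldrum's acids and never exposes the decarboxylation-prone carboxylate to base.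

**Step 8**
Reactants: 11 5-{[4-(benzyloxy)-2,6-dimethoxyphenyl][6-(4-methoxyphenyl)-4-oxo-4H-pyran-2-yl]acetyl}-2,2-dimethyl-1,3-dioxane-4,6-dione
Product: 15 8-[4-(benzyloxy)-2,6-dimethoxyphenyl]-5,7-dihydroxy-2-(4-methoxyphenyl)-4H-chromen-4-one, via acylketene 12 (not isolated), via dienol ketene 13 (not isolated), via cyclohexadienone 14 (not isolated)
Conditions: toluene (0.005 M), reflux, N2
Reagents that add atoms: none
Why: Proposed new method: heating 11 should expel acetone and CO2 to give acylketene 12, whose very acidic C8–H tautomerizes to dienol 13, a dienylketene in which the pyranone C4a=C8a bond is the terminal alkene; thermal six-electron electrocyclization then joins the ketene carbon C5 to C4a (six-membered carbocycle, disrotatory 6π closure, equally readable as C-acylation of the pyranone dienol by the ketene), and cyclohexadienone 14 tautomerizes to the aromatic 5,7-diol. The closest known reactions are acylketene generation by thermolysis of acyl Meldrum's acids and dioxinones, and the dienylketene-to-phenol closure of the Danheiser benzannulation and of arylketene cyclizations. Ring A is the only ring formed and no stereocentre survives, the sp3 C4a of 14 being lost on aromatization. The step needs closure at carbon and only at C4a: C4a is the sole carbon six atoms from C5 within the conjugated system, the existing C8–C8a bond rules out a 6-aryl isomer, and both ortho positions of the aryl ring carry OMe, so the competing cyclization of an arylacetylketene onto its own arene is blocked. High dilution suppresses ketene dimerization, and the neutral medium leaves the benzyl ether and the pyranone untouched.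

**Step 9**
Reactants: 15 8-[4-(benzyloxy)-2,6-dimethoxyphenyl]-5,7-dihydroxy-2-(4-methoxyphenyl)-4H-chromen-4-one
Product: 16 8-[4-(benzyloxy)-2,6-dimethoxyphenyl]-2-(4-methoxyphenyl)-4-oxo-4H-chromene-5,7-diyl diacetate
Conditions: Ac2O, pyridine, DMAP (cat.), rt
Reagents that add atoms: acetic anhydride, CC(=O)OC(C)=O
Why: O-acylation of both phenols (DMAP catalysis also reaches the hydrogen-bonded 5-OH) deactivates ring A of unit 1 toward the electrophile of the next step.

**Step 10**
Reactants: 16 8-[4-(benzyloxy)-2,6-dimethoxyphenyl]-2-(4-methoxyphenyl)-4-oxo-4H-chromene-5,7-diyl diacetate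
Product: 17 8-[3-acetyl-4-(benzyloxy)-2,6-dimethoxyphenyl]-2-(4-methoxyphenyl)-4-oxo-4H-chromene-5,7-diyl diacetate
Conditions: AcOH, (CF3CO)2O, CH2Cl2, 0 °C to rt
Reagents that add atoms: acetic acid, CC(O)=O
Why: Friedel–Crafts acylation by acetyl trifluoroacetate formed in situ should attack the phloroglucinol-triether ring at its only free position type (C3' and C5' are equivalent), since the ester-deactivated ring A and the anisyl ring are far less nucleophilic and no Lewis acid is present to cleave the benzyl ether.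

**Step 11**
Reactants: 17 8-[3-acetyl-4-(benzyloxy)-2,6-dimethoxyphenyl]-2-(4-methoxyphenyl)-4-oxo-4H-chromene-5,7-diyl diacetate
Product: 18 8-(3-acetyl-4-hydroxy-2,6-dimethoxyphenyl)-2-(4-methoxyphenyl)-4-oxo-4H-chromene-5,7-diyl diacetate
Conditions: H2 (1 atm), 10% Pd/C, EtOAc–THF, rt
Reagents that add atoms: none
Why: hydrogenolysis of the aryl benzyl ether frees the phenol para to the biaryl bond, the oxygen that must become O1'' of unit 2, while aryl acetates, aryl methyl ethers and the flavone should be inert at this pressure.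

**Step 12**
Reactants: 18 8-(3-acetyl-4-hydroxy-2,6-dimethoxyphenyl)-2-(4-methoxyphenyl)-4-oxo-4H-chromene-5,7-diyl diacetate; 19 4-isopropoxybenzaldehyde
Product: 21 5,7-dihydroxy-8-{4-hydroxy-2,6-dimethoxy-3-[(2E)-3-(4-isopropoxyphenyl)prop-2-enoyl]phenyl}-2-(4-methoxyphenyl)-4H-chromen-4-one, via triol ketone 20 (not isolated)
Conditions: KOH (50% aq.), EtOH, rt, Ar; then 1 M HCl
Reagents that add atoms: none
Why: Claisen–Schmidt aldol condensation of the ortho-hydroxyacetophenone with the non-enolizable aldehyde should give the E-chalcone (thermodynamic geometry from E1cB dehydration), the hydroxide first saponifying both aryl acetates.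

**Step 13**
Reactants: 21 5,7-dihydroxy-8-{4-hydroxy-2,6-dimethoxy-3-[(2E)-3-(4-isopropoxyphenyl)prop-2-enoyl]phenyl}-2-(4-methoxyphenyl)-4H-chromen-4-one
Product: 22 5,7-dihydroxy-8-[2-(4-isopropoxyphenyl)-5,7-dimethoxy-4-oxo-4H-chromen-6-yl]-2-(4-methoxyphenyl)-4H-chromen-4-one
Conditions: I2 (10 mol%), DMSO, 120–130 °C
Reagents that add atoms: none
Why: iodine-catalysed oxidative cyclization of a 2'-hydroxychalcone in DMSO (oxa-Michael closure, then iodination–elimination with DMSO reoxidizing HI) is the standard flavone synthesis and can close only through the single free ortho-hydroxyl, which gives the 6-linked unit 2.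

**Step 14**
Reactants: 22 5,7-dihydroxy-8-[2-(4-isopropoxyphenyl)-5,7-dimethoxy-4-oxo-4H-chromen-6-yl]-2-(4-methoxyphenyl)-4H-chromen-4-one
Product: 23 5,7-dihydroxy-8-[5-hydroxy-2-(4-hydroxyphenyl)-7-methoxy-4-oxo-4H-chromen-6-yl]-2-(4-methoxyphenyl)-4H-chromen-4-one
Conditions: BCl3 (1 M in CH2Cl2, excess), CH2Cl2, −78 to 0 °C; then H2O
Reagents that add atoms: none
Why: chelation-controlled Lewis-acid dealkylation: BCl3 should cleave the methyl ether peri to the C4'' carbonyl through a six-membered boron chelate and also remove the secondary isopropyl ether, whereas the non-chelated 7''- and 4'-methyl ethers survive at 0 °C.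

**Compound list**
1 | 4-hydroxy-2,6-dimethoxybenzaldehyde | COc1cc(O)cc(OC)c1C=O | starting material
2 | 4-(benzyloxy)-2,6-dimethoxybenzaldehyde | COc1cc(OCc2ccccc2)cc(OC)c1C=O | intermediate
3 | 5-(benzyloxy)-1,3-dimethoxy-2-[2-(methylsulfanyl)-2-(methylsulfinyl)ethenyl]benzene (alkene geometry and sulfur configuration undefined) | COc1cc(OCc2ccccc2)cc(OC)c1C=C(SC)S(C)=O | intermediate
4 | methyl [4-(benzyloxy)-2,6-dimethoxyphenyl]acetate | COC(=O)Cc1c(OC)cc(OCc2ccccc2)cc1OC | intermediate
5 | 1-(4-methoxyphenyl)butane-1,3-dione | COc1ccc(cc1)C(=O)CC(C)=O | starting material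
6 | 1-[4-(benzyloxy)-2,6-dimethoxyphenyl]-6-(4-methoxyphenyl)hexane-2,4,6-trione | COc1ccc(cc1)C(=O)CC(=O)CC(=O)Cc1c(OC)cc(OCc2ccccc2)cc1OC | intermediate
7 | 2-{[4-(benzyloxy)-2,6-dimethoxyphenyl]methyl}-6-(4-methoxyphenyl)-4H-pyran-4-one | COc1ccc(cc1)-c2cc(=O)cc(Cc3c(OC)cc(OCc4ccccc4)cc3OC)o2 | intermediate
8 | [4-(benzyloxy)-2,6-dimethoxyphenyl][6-(4-methoxyphenyl)-4-oxo-4H-pyran-2-yl]acetic acid (racemic) | COc1ccc(cc1)-c2cc(=O)cc(o2)C(C(=O)O)c3c(OC)cc(OCc4ccccc4)cc3OC | intermediate
9 | Meldrum's acid (2,2-dimethyl-1,3-dioxane-4,6-dione) | CC1(C)OC(=O)CC(=O)O1 | starting material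
10 | [4-(benzyloxy)-2,6-dimethoxyphenyl][6-(4-methoxyphenyl)-4-oxo-4H-pyran-2-yl]acetyl chloride (racemic; not isolated) | COc1ccc(cc1)-c2cc(=O)cc(o2)C(C(Cl)=O)c3c(OC)cc(OCc4ccccc4)cc3OC | intermediate
11 | 5-{[4-(benzyloxy)-2,6-dimethoxyphenyl][6-(4-methoxyphenyl)-4-oxo-4H-pyran-2-yl]acetyl}-2,2-dimethyl-1,3-dioxane-4,6-dione (racemic; drawn as keto form) | COc1ccc(cc1)-c2cc(=O)cc(o2)C(C(=O)C3C(=O)OC(C)(C)OC3=O)c4c(OC)cc(OCc5ccccc5)cc4OC | intermediate
12 | 4-[4-(benzyloxy)-2,6-dimethoxyphenyl]-4-[6-(4-methoxyphenyl)-4-oxo-4H-pyran-2-yl]but-1-ene-1,3-dione (acylketene; racemic; not isolated) | COc1ccc(cc1)-c2cc(=O)cc(o2)C(C(=O)C=C=O)c3c(OC)cc(OCc4ccccc4)cc3OC | intermediate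
13 | (3E)-4-[4-(benzyloxy)-2,6-dimethoxyphenyl]-3-hydroxy-4-[6-(4-methoxyphenyl)-4-oxo-4H-pyran-2-yl]buta-1,3-dien-1-one (dienol ketene, pyranonyl cis to the ketenyl carbon; not isolated) | COc1ccc(cc1)-c2cc(=O)cc(o2)/C(c3c(OC)cc(OCc4ccccc4)cc3OC)=C(/O)C=C=O | intermediate
14 | 8-[4-(benzyloxy)-2,6-dimethoxyphenyl]-7-hydroxy-2-(4-methoxyphenyl)-4aH-chromene-4,5-dione (racemic at C4a; not isolated) | COc1ccc(cc1)C2=CC(=O)C3C(=O)C=C(O)C(c4c(OC)cc(OCc5ccccc5)cc4OC)=C3O2 | intermediate
15 | 8-[4-(benzyloxy)-2,6-dimethoxyphenyl]-5,7-dihydroxy-2-(4-methoxyphenyl)-4H-chromen-4-one | COc1ccc(cc1)-c2cc(=O)c3c(O)cc(O)c(-c4c(OC)cc(OCc5ccccc5)cc4OC)c3o2 | intermediate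
16 | 8-[4-(benzyloxy)-2,6-dimethoxyphenyl]-2-(4-methoxyphenyl)-4-oxo-4H-chromene-5,7-diyl diacetate | COc1ccc(cc1)-c2cc(=O)c3c(OC(C)=O)cc(OC(C)=O)c(-c4c(OC)cc(OCc5ccccc5)cc4OC)c3o2 | intermediate
17 | 8-[3-acetyl-4-(benzyloxy)-2,6-dimethoxyphenyl]-2-(4-methoxyphenyl)-4-oxo-4H-chromene-5,7-diyl diacetate | COc1ccc(cc1)-c2cc(=O)c3c(OC(C)=O)cc(OC(C)=O)c(-c4c(OC)cc(OCc5ccccc5)c(C(C)=O)c4OC)c3o2 | intermediate
18 | 8-(3-acetyl-4-hydroxy-2,6-dimethoxyphenyl)-2-(4-methoxyphenyl)-4-oxo-4H-chromene-5,7-diyl diacetate | COc1ccc(cc1)-c2cc(=O)c3c(OC(C)=O)cc(OC(C)=O)c(-c4c(OC)cc(O)c(C(C)=O)c4OC)c3o2 | intermediate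
19 | 4-isopropoxybenzaldehyde | CC(C)Oc1ccc(C=O)cc1 | starting material
20 | 8-(3-acetyl-4-hydroxy-2,6-dimethoxyphenyl)-5,7-dihydroxy-2-(4-methoxyphenyl)-4H-chromen-4-one (not isolated) | COc1ccc(cc1)-c2cc(=O)c3c(O)cc(O)c(-c4c(OC)cc(O)c(C(C)=O)c4OC)c3o2 | intermediate
21 | 5,7-dihydroxy-8-{4-hydroxy-2,6-dimethoxy-3-[(2E)-3-(4-isopropoxyphenyl)prop-2-enoyl]phenyl}-2-(4-methoxyphenyl)-4H-chromen-4-one | COc1ccc(cc1)-c2cc(=O)c3c(O)cc(O)c(-c4c(OC)cc(O)c(C(=O)/C=C/c5ccc(OC(C)C)cc5)c4OC)c3o2 | intermediate
22 | 5,7-dihydroxy-8-[2-(4-isopropoxyphenyl)-5,7-dimethoxy-4-oxo-4H-chromen-6-yl]-2-(4-methoxyphenyl)-4H-chromen-4-one | COc1ccc(cc1)-c2cc(=O)c3c(O)cc(O)c(-c4c(OC)cc5oc(cc(=O)c5c4OC)-c6ccc(OC(C)C)cc6)c3o2 | intermediate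
23 | 5,7-dihydroxy-8-[5-hydroxy-2-(4-hydroxyphenyl)-7-methoxy-4-oxo-4H-chromen-6-yl]-2-(4-methoxyphenyl)-4H-chromen-4-one | COc1ccc(-c2cc(=O)c3c(O)cc(O)c(-c4c(OC)cc5oc(-c6ccc(O)cc6)cc(=O)c5c4O)c3o2)cc1 | target

**Step count**
Total steps: 14. Longest linear sequence: 14 steps (1 to 23); compounds 5, 9 and 19 are bought.

**Steps most likely to fail**

1. Step 8 (new method). The acylketene may dimerize or be lost to adventitious nucleophiles before the C8–H tautomerization and the closure at C4a take place. The fallback sets out from 11 and returns at 15. Compound 11 is heated in methanol, where the ketene is trapped intermolecularly, to give methyl 4-[4-(benzyloxy)-2,6-dimethoxyphenyl]-4-[6-(4-methoxyphenyl)-4-oxo-4H-pyran-2-yl]-3-oxobutanoate F1. Treatment of this β-keto ester with Mg(OMe)2 in MeOH at reflux should remove the C8 proton to give the extended pyranone enolate. That enolate acylates itself at C4a with the ester carbonyl (intramolecular Claisen condensation, the polyketide mode of closing a phloroglucinol ring), and aromatization gives 15. Magnesium chelation is chosen so that the pyranone stays closed and the 8-aryl pattern is kept.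

2. Step 6. The carboxylation may reverse: the lithium carboxylate, or the vinylogous β-keto acid during work-up, can lose CO2 and return 7. The fallback sets out from 7 and returns at 8. The anion of 7 (LiN(SiMe3)2, 2.1 equiv, THF, −78 °C) is trapped irreversibly with Boc2O to give tert-butyl [4-(benzyloxy)-2,6-dimethoxyphenyl][6-(4-methoxyphenyl)-4-oxo-4H-pyran-2-yl]acetate F2, which can be purified and stored. Cleavage with TFA in CH2Cl2 at 0 °C then releases 8 in acidic solution, where it is never a carboxylate salt, and the residue after evaporation is taken straight into step 7.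

3. Step 4. Proton transfer from the arylacetate to the strongly basic dianion may outrun acylation and return both partners. The fallback sets out from 4 and returns at 6. Ester 4 is reduced with i-Bu2AlH in CH2Cl2 at −78 °C to [4-(benzyloxy)-2,6-dimethoxyphenyl]acetaldehyde F3. Aldol addition of the dilithio dianion of 5 at −78 °C, where addition to an aldehyde is faster than enolization, gives 6-[4-(benzyloxy)-2,6-dimethoxyphenyl]-5-hydroxy-1-(4-methoxyphenyl)hexane-1,3-dione F4 (racemic). Oxidation of this β-hydroxy ketone with 2-iodoxybenzoic acid in EtOAc at reflux gives triketone 6.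

**Further compounds**
F1 | step 8 | methyl 4-[4-(benzyloxy)-2,6-dimethoxyphenyl]-4-[6-(4-methoxyphenyl)-4-oxo-4H-pyran-2-yl]-3-oxobutanoate (racemic) | COC(=O)CC(=O)C(c1cc(=O)cc(o1)-c2ccc(OC)cc2)c3c(OC)cc(OCc4ccccc4)cc3OC
F2 | step 6 | tert-butyl [4-(benzyloxy)-2,6-dimethoxyphenyl][6-(4-methoxyphenyl)-4-oxo-4H-pyran-2-yl]acetate (racemic) | COc1ccc(cc1)-c2cc(=O)cc(o2)C(C(=O)OC(C)(C)C)c3c(OC)cc(OCc4ccccc4)cc3OC
F3 | step 4 | [4-(benzyloxy)-2,6-dimethoxyphenyl]acetaldehyde | COc1cc(OCc2ccccc2)cc(OC)c1CC=O
F4 | step 4 | 6-[4-(benzyloxy)-2,6-dimethoxyphenyl]-5-hydroxy-1-(4-methoxyphenyl)hexane-1,3-dione (racemic) | COc1ccc(cc1)C(=O)CC(=O)CC(O)Cc2c(OC)cc(OCc3ccccc3)cc2OC
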